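**Plan**

1. Retrosynthesis: cut the C19–O ester bond, cut the diene back to a terminal alkyne (C15 and C16 come from ethylene), cut C8–O/C7–H back to a Δ7 alkene, cut C9–C11 back to a C9 ketone, and last cut ring A at C1–C10 and C3–C4.
2. Forward: ring B is (R)-carvone; its isopropenyl group becomes a 1-cyanoethyl group (C4, C18, C19) and C10 is methylated; ring A is then closed in one flask by a [3+3] annulation with 1-chloro-3-iodopropane (C1–C2–C3); the C9 side chain, the 8α-hydroxyl, the diene and the ester follow.
3. Enabling feature: in the monocyclic precursor C10 is the α'-carbon of the C9 carbonyl of ring B and C4 is the α-carbon of the C19 nitrile; these two acidic carbons sit 1,3 to each other across C5, so a propane-1,3-diyl bis-electrophile bridges them and makes ring A and both quaternary carbons.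
4. Stereochemistry: C5 comes from (R)-carvone; C10 from alkylation anti to the C5 substituent; C4 from chair closure with the slim nitrile axial beside the C20 methyl; C9 from α-face addition followed by palladium hydride delivery with inversion; C8 from α-face epoxidation and hydride attack at C7.

Key step: step 4

Remark: positions are given in labdane numbering (C1–C20; α is the face of H-5, β the face of the C20 methyl). Compounds 2–4 are carried as epimer mixtures at the two carbons that step 4 makes planar (C10 and C4); their SMILES show the major C10 epimer and leave C4 open. Compounds 7 and 17 are taken as purchased, and carbonate 10 is used crude.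

Step 1
Reactants: 1 (R)-(−)-carvone
Product: 2 (5R,6S)-2,6-dimethyl-5-(prop-1-en-2-yl)cyclohex-2-en-1-one (trans-6-methylcarvone)
Conditions: LiN(iPr)2, THF, −78 °C; MeI, −78 → 0 °C
Reagents that add atoms: iodomethane, CI
Why: Kinetic α'-deprotonation gives the cross-conjugated lithium enolate, which should be methylated mainly anti to the isopropenyl group (enolate alkylation); this centre (future C10) is made planar again in step 4, so its configuration is not critical.

Step 2
Reactants: 2 trans-6-methylcarvone
Product: 3 (5S,6S)-5-(1-hydroxypropan-2-yl)-2,6-dimethylcyclohex-2-en-1-one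
Conditions: 9-BBN (1.1 equiv), THF, 0 °C → rt; then aq NaOAc, 30% H2O2, 0 °C → rt
Reagents that add atoms: hydrogen peroxide, OO
Why: Anti-Markovnikov hydroboration–oxidation, in which 9-BBN should add to the unhindered 1,1-disubstituted alkene much faster than it touches the conjugated trisubstituted enone and the acetate-buffered peroxide spares the enone; the new centre at C4 is uncontrolled and need not be controlled, because it becomes a carbanion in step 4.

Step 3
Reactants: 3 hydroxy enone
Product: 4 2-[(1S,2S)-2,4-dimethyl-3-oxocyclohex-4-en-1-yl]propanenitrile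
Conditions: TEMPO (0.1 equiv), PhI(OAc)2 (2.2 equiv), NH4OAc (4 equiv), MeCN/H2O 9:1, rt
Reagents that add atoms: ammonium acetate, [NH4+].CC(=O)[O-]
Why: One-pot oxidation of the primary alcohol to the aldehyde, imine formation with ammonia and a second oxidation give the nitrile (oxidative conversion of an alcohol to a nitrile); no stereocentre is set, and the nitrile is the small, linear acidifying group that C4 needs in step 4.

Step 4
Reactants: 4 keto nitrile
Product: 6 9-oxo-11,12,13,14,15,16-hexanorlabd-7-en-19-nitrile (trans-fused; 4β-cyano; 10β-methyl), via chloropropyl ketonitrile 5 (not isolated)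
Conditions: LiN(iPr)2 (1.05 equiv), THF, −78 °C; DMPU, 1-chloro-3-iodopropane (1.05 equiv), −78 → −10 °C; then −78 °C, LiN(iPr)2 (1.3 equiv), → rt
Reagents that add atoms: 1-chloro-3-iodopropane, ClCCCI
Why: The first charge of LiN(iPr)2 removes the most acidic proton, H-10 next to the C9 carbonyl (about five pKa units below the α-cyano proton), and the cross-conjugated lithium enolate displaces iodide from 1-chloro-3-iodopropane to form C1–C10, after which the second charge metalates C4 (the ketone now has no α'-proton and γ-deprotonation of the enone is kinetically slower) and the N-lithiated ketenimine displaces chloride to form C3–C4. The closest known reaction types are the α'-alkylation of 6-alkylcarvone enolates to quaternary carbons and the cycloalkylation of metalated nitriles, which together amount to a [3+3] annulation of a 1,3-dinucleophile with a 1,3-dielectrophile. Ring A closes in the 6-exo-tet mode, and since the C10–C1 and C5–C4 bonds are trans on ring B and both equatorial in the reacting conformer, only the trans-fused decalin can form. C10 is controlled by the C5 stereocentre: the iodide should approach the planar enolate anti to the 1-cyanoethyl group, so the C20 methyl ends β, cis to C4. C4 is controlled by the now axial C20 methyl: in the chair-like transition state the C4 substituent that becomes axial lies 1,3-diaxial to C20, so the slim linear C=C=N–Li unit should take this position and the C18 methyl go equatorial, giving the 4β-cyano (C19 axial) configuration. The step needs C10 to react before C4 (secured by the pKa order and the stepwise addition of base), iodide to leave before chloride (leaving-group order) and C- rather than O-alkylation (lithium enolate with a soft primary iodide in THF/DMPU).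

Step 5
Reactants: 6 bicyclic enone nitrile; 7 (4-bromobut-1-yn-1-yl)trimethylsilane
Product: 10 tertiary allylic methyl carbonate (9β-OCO2Me; 9α-[4-(trimethylsilyl)but-3-yn-1-yl]; Δ7; 19-nitrile), via Grignard reagent 8 (not isolated), via bromomagnesium alkoxide 9 (not isolated)
Conditions: 7, Mg, THF, rt; then 6, LaCl3·2LiCl (1 equiv), THF, 0 °C; then ClCO2Me, 0 °C → rt
Reagents that add atoms: methyl chloroformate, COC(=O)Cl
Why: Grignard 1,2-addition to the C9 ketone, which has no α-hydrogen (LaCl3·2LiCl suppresses reduction and conjugate addition), should occur from the α-face opposite the axial C20 methyl, placing the chain α and the oxygen β, and the alkoxide is acylated in the flask to the allylic carbonate needed in step 6.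

Step 6
Reactants: 10 tertiary allylic methyl carbonate
Product: 11 14-(trimethylsilyl)-15,16-dinorlabd-7-en-13-yne-19-nitrile (9α-H)
Conditions: Pd(OAc)2 (5 mol%), PBu3 (20 mol%), HCO2H, Et3N, THF, 40 °C
Reagents that add atoms: none
Why: Tsuji–Trost-type ionisation by zerovalent palladium takes place anti to the β-carbonate, and the palladium formate should then pass hydride to the more substituted allyl terminus C9 on the same α-face (allylic formate hydrogenolysis), which sets 9α-H with the side chain β and leaves the Δ7 alkene.

Step 7
Reactants: 11 alkenyl nitrile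
Product: 12 14-(trimethylsilyl)-15,16-dinorlabd-7-en-13-yn-19-al
Conditions: iBu2AlH (1.5 equiv), toluene, −78 → 0 °C; then 1 M aq HCl, 0 °C
Reagents that add atoms: water, O
Why: Partial reduction of the hindered axial nitrile to the N-aluminoimine and hydrolysis give the C19 aldehyde (nitrile-to-aldehyde reduction); no stereocentre changes because C4 is quaternary.

Step 8
Reactants: 12 alkenyl aldehyde
Product: 13 7α,8α-epoxy-14-(trimethylsilyl)-15,16-dinorlabd-13-yn-19-al
Conditions: mCPBA (1.05 equiv), NaHCO3, CH2Cl2, 0 °C
Reagents that add atoms: mCPBA, OOC(=O)c1cccc(Cl)c1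
Why: Prilezhaev epoxidation of the trisubstituted Δ7 alkene should occur on the α-face, away from the axial C20 methyl, to give the 7α,8α-epoxide, and the electron-rich alkene should react faster than the hindered aldehyde is oxidised.

Step 9
Reactants: 13 epoxy aldehyde
Product: 15 15,16-dinorlabd-13-yne-8α,19-diol, via silylalkyne diol 14 (not isolated)
Conditions: LiAlH4 (3 equiv), THF, 0 → 65 °C; cool, MeOH, then K2CO3, rt
Reagents that add atoms: none
Why: Hydride should open the epoxide by SN2 attack at the less substituted C7 from the β-face, so the C8–O bond stays α and becomes the 8α tertiary alcohol, the aldehyde is reduced to the C19 alcohol in the same operation, and basic methanol then cleaves the alkynyl C–Si bond (protodesilylation).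

Step 10
Reactants: 15 alkyne diol
Product: 16 labda-13(16),14-diene-8α,19-diol
Conditions: ethylene (1 atm), second-generation Grubbs catalyst (H2IMes)(PCy3)Cl2Ru=CHPh (5 mol%), CH2Cl2, 40 °C
Reagents that add atoms: ethylene, C=C
Why: Cross enyne metathesis of the terminal alkyne with ethylene gives the 2-substituted buta-1,3-diene directly (C15 and C16 from ethylene), the remote free hydroxyls should be tolerated, and no stereocentre is involved.

Step 11
Reactants: 16 diene diol; 17 (E)-4-acetoxycinnamic acid
Product: 18 8α-hydroxylabda-13(16),14-dien-19-yl (E)-4-acetoxycinnamate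
Conditions: DCC (1.3 equiv), DMAP (0.2 equiv), CH2Cl2, 0 °C → rt
Reagents that add atoms: none
Why: Steglich esterification should acylate only the primary C19 alcohol, the tertiary 8α-hydroxyl being unreactive under these conditions, while the acetate on the phenol prevents self-acylation of the acid.

Step 12
Reactants: 18 acetoxycinnamate
Product: 19 8α-hydroxylabda-13(16),14-dien-19-yl p-hydroxycinnamate (target)
Conditions: K2CO3 (0.5 equiv), MeOH, 0 °C
Reagents that add atoms: none
Why: Methanolysis should cleave the activated aryl acetate much faster than the hindered neopentyl-type cinnamate (chemoselective transesterification), freeing the phenol and leaving the (E)-ester, the diene and all stereocentres untouched.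

**Compound list**

1 | (R)-(−)-carvone, (5R)-2-methyl-5-(prop-1-en-2-yl)cyclohex-2-en-1-one | O=C1C[C@H](C(C)=C)CC=C1C | starting material
2 | (5R,6S)-2,6-dimethyl-5-(prop-1-en-2-yl)cyclohex-2-en-1-one (trans-6-methylcarvone; minor 6-epimer carried along) | O=C1[C@@H](C)[C@H](C(C)=C)CC=C1C | intermediate
3 | (5S,6S)-5-(1-hydroxypropan-2-yl)-2,6-dimethylcyclohex-2-en-1-one (both epimers at the side-chain carbon, future C4) | O=C1[C@@H](C)[C@H](C(C)CO)CC=C1C | intermediate
4 | 2-[(1S,2S)-2,4-dimethyl-3-oxocyclohex-4-en-1-yl]propanenitrile (both epimers at the α-cyano carbon, future C4) | O=C1[C@@H](C)[C@H](C(C)C#N)CC=C1C | intermediate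
5 | 2-[2-(3-chloropropyl)-2,4-dimethyl-3-oxocyclohex-4-en-1-yl]propanenitrile; at the new quaternary carbon (future C10) the methyl is cis and the 3-chloropropyl chain trans to the cyanoethyl group | O=C1[C@@](C)(CCCCl)[C@H](C(C)C#N)CC=C1C | intermediate
6 | 9-oxo-11,12,13,14,15,16-hexanorlabd-7-en-19-nitrile (1,4a,6-trimethyl-5-oxo-1,2,3,4,4a,5,8,8a-octahydronaphthalene-1-carbonitrile; trans-fused, 4β-cyano, 4α-methyl, 10β-methyl, 5α-H) | O=C1[C@@]2(C)CCC[C@](C)(C#N)[C@@H]2CC=C1C | intermediate
7 | (4-bromobut-1-yn-1-yl)trimethylsilane | C[Si](C)(C)C#CCCBr | starting material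
8 | [4-(trimethylsilyl)but-3-yn-1-yl]magnesium bromide | C[Si](C)(C)C#CCC[Mg]Br | intermediate
9 | bromomagnesium 9β-alkoxide of the adduct of 8 and 6 (side chain 9α) | C[Si](C)(C)C#CCC[C@@]1([O-])[C@@]2(C)CCC[C@](C)(C#N)[C@@H]2CC=C1C.[Mg+]Br | intermediate
10 | methyl carbonate of the tertiary allylic alcohol: 9β-(methoxycarbonyloxy)-9α-[4-(trimethylsilyl)but-3-yn-1-yl]-11,12,13,14,15,16-hexanorlabd-7-en-19-nitrile | C[Si](C)(C)C#CCC[C@@]1(OC(=O)OC)[C@@]2(C)CCC[C@](C)(C#N)[C@@H]2CC=C1C | intermediate
11 | 14-(trimethylsilyl)-15,16-dinorlabd-7-en-13-yne-19-nitrile (9α-H, side chain β) | C[Si](C)(C)C#CCC[C@@H]1[C@@]2(C)CCC[C@](C)(C#N)[C@@H]2CC=C1C | intermediate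
12 | 14-(trimethylsilyl)-15,16-dinorlabd-7-en-13-yn-19-al | C[Si](C)(C)C#CCC[C@@H]1[C@@]2(C)CCC[C@](C)(C=O)[C@@H]2CC=C1C | intermediate
13 | 7α,8α-epoxy-14-(trimethylsilyl)-15,16-dinorlabd-13-yn-19-al | C[Si](C)(C)C#CCC[C@@H]1[C@@]2(C)CCC[C@](C)(C=O)[C@@H]2C[C@H]3O[C@]31C | intermediate
14 | 14-(trimethylsilyl)-15,16-dinorlabd-13-yne-8α,19-diol | C[Si](C)(C)C#CCC[C@@H]1[C@@]2(C)CCC[C@](C)(CO)[C@@H]2CC[C@@]1(C)O | intermediate
15 | 15,16-dinorlabd-13-yne-8α,19-diol | C#CCC[C@@H]1[C@@]2(C)CCC[C@](C)(CO)[C@@H]2CC[C@@]1(C)O | intermediate
16 | labda-13(16),14-diene-8α,19-diol | C=CC(=C)CC[C@@H]1[C@@]2(C)CCC[C@](C)(CO)[C@@H]2CC[C@@]1(C)O | intermediate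
17 | (E)-4-acetoxycinnamic acid, (2E)-3-[4-(acetyloxy)phenyl]prop-2-enoic acid | CC(=O)Oc1ccc(/C=C/C(=O)O)cc1 | starting material
18 | 8α-hydroxylabda-13(16),14-dien-19-yl (E)-4-acetoxycinnamate | C=CC(=C)CC[C@@H]1[C@@]2(C)CCC[C@](C)(COC(=O)/C=C/c3ccc(OC(C)=O)cc3)[C@@H]2CC[C@@]1(C)O | intermediate
19 | 8α-hydroxylabda-13(16),14-dien-19-yl p-hydroxycinnamate | C=CC(=C)CC[C@@H]1[C@@]2(C)CCC[C@](C)(COC(=O)/C=C/c3ccc(O)cc3)[C@@H]2CC[C@@]1(C)O | target

**Totals**

Total step count: 12. Longest linear sequence: 12 steps, from (R)-carvone; 7 and 17 enter as purchased materials.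

**Steps most likely to fail**

Step 4. The hindered tetrasubstituted enolate may alkylate only slowly with an unactivated primary iodide, which would allow proton exchange, O-alkylation or premature reaction at C4. In the second stage, γ-deprotonation of the enone may compete with metalation of the nitrile. The fallback sets out from 4 and returns at 6. The lithium enolate of 4 is alkylated with the far more reactive allyl bromide to give the C10-allyl ketonitrile F1. Chemoselective hydroboration–oxidation of its vinyl group (9-BBN; H2O2, NaOAc) gives the 3-hydroxypropyl ketonitrile F2. I2, PPh3 and imidazole convert this into the 3-iodopropyl ketonitrile F3. LiN(iPr)2 at −78 °C then closes ring A through the metalated nitrile to give 6. The two C–C bonds are thus made in separate, individually known steps.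

Step 6. Hydride may be delivered to the wrong allyl terminus (giving the tetrasubstituted Δ8 alkene), β-hydride elimination may give dienes, or facial fidelity may be lost through palladium exchange on the allyl complex. The fallback sets out from 6 (with 8 made from 7 as in step 5) and returns at 11. The Grignard adduct is protonated instead of acylated, giving the tertiary allylic alcohol F4. Pyridinium chlorochromate, (C5H5NH)[CrO3Cl], effects the Babler–Dauben oxidative 1,3-transposition to the 8-en-7-one F5. Luche reduction (NaBH4, CeCl3·7H2O, MeOH) should deliver hydride from the α-face and give the 7β-allylic alcohol F6. Mitsunobu displacement with 2-nitrobenzenesulfonylhydrazide (PPh3, diethyl azodicarboxylate, −30 °C) inverts C7 to the N-allyl sulfonylhydrazide F7. On warming this loses the sulfinic acid to give the allylic diazene F8, whose retro-ene loss of nitrogen places hydrogen on the α-face of C9 and gives 11.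

Step 8. The α-quaternary aldehyde may be oxidised (Baeyer–Villiger-type loss of the C19 carbon) in competition with epoxidation, or the epoxide may open under the acidic by-product. The fallback sets out from 12 and returns at 15. NaBH4 in MeOH first reduces the aldehyde to the alkenol F9, so no oxidisable carbonyl remains. mCPBA then epoxidises the Δ7 alkene from the α-face to the epoxy alcohol F10. LiAlH4 followed by K2CO3 in MeOH, as in step 9, gives 15.

**Further compounds**

F1 | step 4 | 2-[2-allyl-2,4-dimethyl-3-oxocyclohex-4-en-1-yl]propanenitrile (allyl trans to the cyanoethyl group) | O=C1[C@@](C)(CC=C)[C@H](C(C)C#N)CC=C1C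
F2 | step 4 | 2-[2-(3-hydroxypropyl)-2,4-dimethyl-3-oxocyclohex-4-en-1-yl]propanenitrile | O=C1[C@@](C)(CCCO)[C@H](C(C)C#N)CC=C1C
F3 | step 4 | 2-[2-(3-iodopropyl)-2,4-dimethyl-3-oxocyclohex-4-en-1-yl]propanenitrile | O=C1[C@@](C)(CCCI)[C@H](C(C)C#N)CC=C1C
F4 | step 6 | 9β-hydroxy-9α-[4-(trimethylsilyl)but-3-yn-1-yl]-11,12,13,14,15,16-hexanorlabd-7-en-19-nitrile | C[Si](C)(C)C#CCC[C@@]1(O)[C@@]2(C)CCC[C@](C)(C#N)[C@@H]2CC=C1C
F5 | step 6 | 7-oxo-14-(trimethylsilyl)-15,16-dinorlabd-8-en-13-yne-19-nitrile | C[Si](C)(C)C#CCCC1[C@@]2(C)CCC[C@](C)(C#N)[C@@H]2CC(=O)C=1C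
F6 | step 6 | 7β-hydroxy-14-(trimethylsilyl)-15,16-dinorlabd-8-en-13-yne-19-nitrile | C[Si](C)(C)C#CCCC1[C@@]2(C)CCC[C@](C)(C#N)[C@@H]2C[C@H](O)C=1C
F7 | step 6 | N-(7α-allylic) N-(2-nitrobenzenesulfonyl)hydrazine derived from F6 | C[Si](C)(C)C#CCCC1[C@@]2(C)CCC[C@](C)(C#N)[C@@H]2C[C@@H](N(N)S(=O)(=O)c3ccccc3[N+](=O)[O-])C=1C
F8 | step 6 | 7α-diazenyl-14-(trimethylsilyl)-15,16-dinorlabd-8-en-13-yne-19-nitrile | C[Si](C)(C)C#CCCC1[C@@]2(C)CCC[C@](C)(C#N)[C@@H]2C[C@@H](N=N)C=1C
F9 | step 8 | 14-(trimethylsilyl)-15,16-dinorlabd-7-en-13-yn-19-ol | C[Si](C)(C)C#CCC[C@@H]1[C@@]2(C)CCC[C@](C)(CO)[C@@H]2CC=C1C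
F10 | step 8 | 7α,8α-epoxy-14-(trimethylsilyl)-15,16-dinorlabd-13-yn-19-ol | C[Si](C)(C)C#CCC[C@@H]1[C@@]2(C)CCC[C@](C)(CO)[C@@H]2C[C@H]3O[C@]31C
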